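Ring A is removed entirely. Because the bond C4a–C8a belongs both to the benzene ring and to the oxygen-bearing alkene of ring C, ring C can be completed beforehand as a 2,3-dihydro-4-pyranone that already holds C2, C3 and the ester. A diazoacetyl group on that alkene carbon brings C8 and C5; benzyl ethynyl ether brings C6 and C7. Irradiation, then gentle warming, makes C8–C8a, C5–C6, C7–C8 and C4a–C5 in one operation and gives the arene with 5-OH free and O7 benzylated under neutral conditions. The precursor is the (2R,3R)-3-acyloxy-2-phenyl-6-(diazoacetyl)dihydropyranone, reached from a purchased (S)-hydroxy ester with O3 introduced trans to phenyl after ring closure.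

Key step: step 11

Remark on stereochemistry: syn-dihydroxylation of an (E)-cinnamoyl precursor would place O3 and phenyl cis once O1 closes the ring, and a free 3-hydroxyl could close a furanone instead; ring C is therefore closed with O1 as its only hydroxyl and O3 is added afterwards on the face opposite phenyl.

Remark on materials: ethyl (S)-3-hydroxy-3-phenylpropanoate and (R)-2-methylbutanoic acid are taken as purchased single enantiomers, diazomethane is generated separately from N-methyl-N-nitroso-p-toluenesulfonamide, and benzyl ethynyl ether is assumed to survive several hours below 25 °C.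

Step 1
Reactants: 1 ethyl (3S)-3-hydroxy-3-phenylpropanoate
Product: 2 ethyl (3S)-3-phenyl-3-[(triethylsilyl)oxy]propanoate
Conditions: Et3SiCl (1.2 equiv), imidazole (2 equiv), CH2Cl2, 0 °C → rt
Reagents that add atoms: chlorotriethylsilane, CC[Si](Cl)(CC)CC
Why: Imidazole-mediated silylation of a secondary benzylic alcohol is routine, and the triethylsilyl ether should mask the only hydroxyl through the three basic steps that follow while remaining removable with dilute acid.

Step 2
Reactants: 2 ethyl (3S)-3-phenyl-3-[(triethylsilyl)oxy]propanoate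
Product: 3 (3S)-N-methoxy-N-methyl-3-phenyl-3-[(triethylsilyl)oxy]propanamide
Conditions: MeNH(OMe)·HCl (1.5 equiv), i-PrMgCl (3.0 equiv), THF, −20 → 0 °C; aq. NH4Cl
Reagents that add atoms: N,O-dimethylhydroxylamine hydrochloride, CNOC.Cl
Why: Weinreb amide formation from an ester with the chloromagnesium amide of N,O-dimethylhydroxylamine is standard for β-silyloxy esters and should leave the benzylic stereocentre untouched.

Step 3
Reactants: 3 (3S)-N-methoxy-N-methyl-3-phenyl-3-[(triethylsilyl)oxy]propanamide
Product: 4 (4S)-4-phenyl-4-[(triethylsilyl)oxy]butan-2-one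
Conditions: MeMgBr (1.5 equiv), THF, 0 °C; aq. NH4Cl
Reagents that add atoms: methylmagnesium bromide, C[Mg]Br
Why: Grignard addition to a Weinreb amide stops at the chelated tetrahedral adduct, so a single methyl group should be delivered and the methyl ketone appears only on work-up.

Step 4
Reactants: 4 (4S)-4-phenyl-4-[(triethylsilyl)oxy]butan-2-one; 5 di-tert-butyl oxalate
Product: 6 tert-butyl (6S)-2,4-dioxo-6-phenyl-6-[(triethylsilyl)oxy]hexanoate
Conditions: LiN(SiMe3)2 (1.2 equiv), THF, −78 °C; then 5 (1.3 equiv), −78 → −20 °C; AcOH quench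
Reagents that add atoms: none
Why: Kinetic deprotonation at the methyl group followed by crossed Claisen condensation with the non-enolisable oxalate is a standard entry to 2,4-dioxo esters, and the acidic product should be held as its enolate until the quench.

Step 5
Reactants: 6 tert-butyl (6S)-2,4-dioxo-6-phenyl-6-[(triethylsilyl)oxy]hexanoate
Product: 8 tert-butyl (2S)-4-oxo-2-phenyl-3,4-dihydro-2H-pyran-6-carboxylate, via hydroxy diketo ester 7 (not isolated)
Conditions: 1 M aq. HCl, THF, 0 °C → rt; then TsOH·H2O (0.1 equiv), CH2Cl2, 4 Å MS, rt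
Reagents that add atoms: none
Why: Dilute acid should remove the silyl group, the freed benzylic hydroxyl is the only nucleophile that can reach the keto group next to the ester through a six-membered ring, and loss of water then gives the vinylogous ester (cyclodehydration of a δ-hydroxy-1,3-dicarbonyl compound) without touching the stereocentre.

Step 6
Reactants: 8 tert-butyl (2S)-4-oxo-2-phenyl-3,4-dihydro-2H-pyran-6-carboxylate; 9 (2R)-2-methylbutanoic acid
Product: 10 tert-butyl (2R,3R)-3-{[(2R)-2-methylbutanoyl]oxy}-4-oxo-2-phenyl-3,4-dihydro-2H-pyran-6-carboxylate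
Conditions: Mn(OAc)3·2H2O (3 equiv) pre-heated with 9 (12 equiv, excess recovered by base extraction) in benzene under a Dean–Stark trap; then 8, reflux
Reagents that add atoms: none
Why: α'-Acyloxylation of enones by trivalent manganese acetate in the presence of a carboxylic acid is a known reaction that is trans-selective on 2-substituted 2,3-dihydro-4-pyranones, the carboxylate being delivered to C3 on the face opposite the C2 phenyl group, which should set the 3R centre under substrate control.

Step 7
Reactants: 10 tert-butyl (2R,3R)-3-{[(2R)-2-methylbutanoyl]oxy}-4-oxo-2-phenyl-3,4-dihydro-2H-pyran-6-carboxylate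
Product: 11 (2R,3R)-3-{[(2R)-2-methylbutanoyl]oxy}-4-oxo-2-phenyl-3,4-dihydro-2H-pyran-6-carboxylic acid
Conditions: CF3CO2H–CH2Cl2 (1:4), 0 °C → rt
Reagents that add atoms: none
Why: Acidolysis of a tert-butyl ester with trifluoroacetic acid proceeds by loss of isobutene and should leave the secondary ester, the ketone and both ring stereocentres alone.

Step 8
Reactants: 11 (2R,3R)-3-{[(2R)-2-methylbutanoyl]oxy}-4-oxo-2-phenyl-3,4-dihydro-2H-pyran-6-carboxylic acid
Product: 13 (2R,3R)-6-(diazoacetyl)-4-oxo-2-phenyl-3,4-dihydro-2H-pyran-3-yl (2R)-2-methylbutanoate, via acid chloride 12 (not isolated)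
Conditions: 1-chloro-N,N,2-trimethylprop-1-en-1-amine (1.2 equiv), CH2Cl2, 0 °C → rt; then added to CH2N2 (3 equiv), Et2O, −20 → 0 °C
Reagents that add atoms: diazomethane, C=[N+]=[N-]
Why: The chloroenamine should give the acid chloride under neutral conditions and acylation of diazomethane (first stage of the Arndt–Eistert sequence) is fast at low temperature, a second equivalent taking up HCl, while the ring alkene, deactivated by the donor O1, should be a poor dipolarophile at −20 °C.

Step 9
Reactants: 14 benzyl alcohol; 15 trichloroethylene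
Product: 16 benzyl (E)-1,2-dichloroethenyl ether
Conditions: KH (1.5 equiv), THF, 0 °C; then 15 (1.1 equiv), −50 °C → rt
Reagents that add atoms: none
Why: The alkoxide converts trichloroethylene into dichloroacetylene and adds to it in an anti sense, which is the established route to (E)-1,2-dichlorovinyl ethers.

Step 10
Reactants: 16 benzyl (E)-1,2-dichloroethenyl ether
Product: 19 benzyl ethynyl ether, via benzyl chloroethynyl ether 17 (not isolated), via lithium benzyloxyethynide 18 (not isolated)
Conditions: n-BuLi (2.3 equiv), THF, −78 → −40 °C; MeOH, −78 °C; cold aqueous work-up, used at once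
Reagents that add atoms: none
Why: Two equivalents of n-BuLi effect dehydrochlorination and then chlorine–lithium exchange, and protonation of the lithium alkoxyacetylide at −78 °C should give the terminal ynol ether, which is kept cold because benzyl alkynyl ethers rearrange sigmatropically on warming.

Step 11
Reactants: 13 (2R,3R)-6-(diazoacetyl)-4-oxo-2-phenyl-3,4-dihydro-2H-pyran-3-yl (2R)-2-methylbutanoate; 19 benzyl ethynyl ether
Product: 24 (2R,3R)-7-(benzyloxy)-5-hydroxy-4-oxo-2-phenyl-3,4-dihydro-2H-chromen-3-yl (2R)-2-methylbutanoate, via vinylketene 20 (not isolated), via cyclobutenone 21 (not isolated), via dienylketene 22 (not isolated), via cyclohexadienone 23 (not isolated)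
Conditions: 19 (3 equiv), ClCH2CH2Cl (0.1 M), 405 nm LEDs, 15 °C, until N2 evolution stops; solvent and surplus 19 removed under high vacuum below 20 °C; then PhMe, 80 °C, dark
Reagents that add atoms: none
Why: Excitation of the diazo ketone releases N2 while C8a shifts from the carbonyl carbon to the former diazo carbon (photochemical Wolff rearrangement) to give vinylketene 20, and the unsubstituted, nucleophilic carbon of the ynol ether then bonds to the ketene carbonyl carbon and the oxygen-bearing carbon to the ketene α-carbon, so that [2+2] cycloaddition gives cyclobutenone 21. Warming opens 21 in a reversible 4π electrocyclic step to dienylketene 22, ring A closes by a thermal disrotatory 6π electrocyclisation between the ketene carbon (C5) and C4a to give 23, and enolisation of 23 gives the chelated phenol. The closest known reaction is the Danheiser benzannulation in its photochemical Wolff form, shown for α,β-unsaturated α'-diazo ketones with alkoxy- and siloxyalkynes. No stereocentre is formed, since the sp3 carbons of 21 and 23 revert to sp2, and C2, C3 and the ester centre meet neither acid nor base. The regiochemistry needed, oxygen on C7 and not on C6, follows from the polarisation of the ynol ether, and closure can occur only at C4a because the other substituent of C8a is the ring oxygen. Chemoselectivity between the two chromophores is sought by irradiating at 405 nm, where the diazo ketone absorbs and the vinylogous ester should not, and the hydrogen-bonded 5-OH of 24 is a poor trap for ketenes.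

Step 12
Reactants: 24 (2R,3R)-7-(benzyloxy)-5-hydroxy-4-oxo-2-phenyl-3,4-dihydro-2H-chromen-3-yl (2R)-2-methylbutanoate
Product: 25 (2R,3R)-5,7-dihydroxy-4-oxo-2-phenyl-3,4-dihydro-2H-chromen-3-yl (2R)-2-methylbutanoate
Conditions: H2 (1 atm), 10% Pd/C, EtOAc, rt, stopped at full conversion
Reagents that add atoms: none
Why: Hydrogenolysis of an aryl benzyl ether over Pd/C is neutral and is routinely used on 5-hydroxyflavanones without cleaving the C2–O1 bond or reducing the hydrogen-bonded ketone, so the ester and all three stereocentres should survive.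

Compound list
1 | ethyl (3S)-3-hydroxy-3-phenylpropanoate | CCOC(=O)C[C@H](O)c1ccccc1 | starting material
2 | ethyl (3S)-3-phenyl-3-[(triethylsilyl)oxy]propanoate | CCOC(=O)C[C@H](O[Si](CC)(CC)CC)c1ccccc1 | intermediate
3 | (3S)-N-methoxy-N-methyl-3-phenyl-3-[(triethylsilyl)oxy]propanamide | CON(C)C(=O)C[C@H](O[Si](CC)(CC)CC)c1ccccc1 | intermediate
4 | (4S)-4-phenyl-4-[(triethylsilyl)oxy]butan-2-one | CC(=O)C[C@H](O[Si](CC)(CC)CC)c1ccccc1 | intermediate
5 | di-tert-butyl oxalate | CC(C)(C)OC(=O)C(=O)OC(C)(C)C | starting material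
6 | tert-butyl (6S)-2,4-dioxo-6-phenyl-6-[(triethylsilyl)oxy]hexanoate (largely enolised) | CC(C)(C)OC(=O)C(=O)CC(=O)C[C@H](O[Si](CC)(CC)CC)c1ccccc1 | intermediate
7 | tert-butyl (6S)-6-hydroxy-2,4-dioxo-6-phenylhexanoate | CC(C)(C)OC(=O)C(=O)CC(=O)C[C@H](O)c1ccccc1 | intermediate (not isolated)
8 | tert-butyl (2S)-4-oxo-2-phenyl-3,4-dihydro-2H-pyran-6-carboxylate | CC(C)(C)OC(=O)C1=CC(=O)C[C@@H](c2ccccc2)O1 | intermediate
9 | (2R)-2-methylbutanoic acid | CC[C@@H](C)C(=O)O | starting material
10 | tert-butyl (2R,3R)-3-{[(2R)-2-methylbutanoyl]oxy}-4-oxo-2-phenyl-3,4-dihydro-2H-pyran-6-carboxylate | CC[C@@H](C)C(=O)O[C@H]1C(=O)C=C(C(=O)OC(C)(C)C)O[C@@H]1c1ccccc1 | intermediate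
11 | (2R,3R)-3-{[(2R)-2-methylbutanoyl]oxy}-4-oxo-2-phenyl-3,4-dihydro-2H-pyran-6-carboxylic acid | CC[C@@H](C)C(=O)O[C@H]1C(=O)C=C(C(=O)O)O[C@@H]1c1ccccc1 | intermediate
12 | (2R,3R)-6-(chlorocarbonyl)-4-oxo-2-phenyl-3,4-dihydro-2H-pyran-3-yl (2R)-2-methylbutanoate | CC[C@@H](C)C(=O)O[C@H]1C(=O)C=C(C(=O)Cl)O[C@@H]1c1ccccc1 | intermediate (not isolated)
13 | (2R,3R)-6-(diazoacetyl)-4-oxo-2-phenyl-3,4-dihydro-2H-pyran-3-yl (2R)-2-methylbutanoate | CC[C@@H](C)C(=O)O[C@H]1C(=O)C=C(C(=O)C=[N+]=[N-])O[C@@H]1c1ccccc1 | intermediate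
14 | benzyl alcohol | OCc1ccccc1 | starting material
15 | trichloroethylene | ClC=C(Cl)Cl | starting material
16 | benzyl (E)-1,2-dichloroethenyl ether | Cl/C=C(/Cl)OCc1ccccc1 | intermediate
17 | benzyl chloroethynyl ether | ClC#COCc1ccccc1 | intermediate (not isolated)
18 | lithium 2-(benzyloxy)ethynide | [Li]C#COCc1ccccc1 | intermediate (not isolated)
19 | benzyl ethynyl ether | C#COCc1ccccc1 | intermediate
20 | (2R,3R)-4-oxo-6-(2-oxoethenyl)-2-phenyl-3,4-dihydro-2H-pyran-3-yl (2R)-2-methylbutanoate | CC[C@@H](C)C(=O)O[C@H]1C(=O)C=C(C=C=O)O[C@@H]1c1ccccc1 | intermediate (not isolated)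
21 | (2R,3R)-6-[2-(benzyloxy)-4-oxocyclobut-2-en-1-yl]-4-oxo-2-phenyl-3,4-dihydro-2H-pyran-3-yl (2R)-2-methylbutanoate, both epimers at the cyclobutene CH | CC[C@@H](C)C(=O)O[C@H]1C(=O)C=C(C2C(=O)C=C2OCc3ccccc3)O[C@@H]1c1ccccc1 | intermediate (not isolated)
22 | (2R,3R)-6-[(1E)-2-(benzyloxy)-4-oxobuta-1,3-dien-1-yl]-4-oxo-2-phenyl-3,4-dihydro-2H-pyran-3-yl (2R)-2-methylbutanoate | CC[C@@H](C)C(=O)O[C@H]1C(=O)C=C(/C=C(\C=C=O)OCc2ccccc2)O[C@@H]1c1ccccc1 | intermediate (not isolated)
23 | (2R,3R)-7-(benzyloxy)-4,5-dioxo-2-phenyl-3,4,4a,5-tetrahydro-2H-chromen-3-yl (2R)-2-methylbutanoate, C4a unassigned | CC[C@@H](C)C(=O)O[C@H]1C(=O)C2C(=O)C=C(OCc3ccccc3)C=C2O[C@@H]1c1ccccc1 | intermediate (not isolated)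
24 | (2R,3R)-7-(benzyloxy)-5-hydroxy-4-oxo-2-phenyl-3,4-dihydro-2H-chromen-3-yl (2R)-2-methylbutanoate | CC[C@@H](C)C(=O)O[C@H]1C(=O)c2c(O)cc(OCc3ccccc3)cc2O[C@@H]1c1ccccc1 | intermediate
25 | (2R,3R)-5,7-dihydroxy-4-oxo-2-phenyl-3,4-dihydro-2H-chromen-3-yl (2R)-2-methylbutanoate | CC[C@@H](C)C(=O)O[C@H]1C(=O)c2c(O)cc(O)cc2O[C@@H]1c1ccccc1 | target

Total step count: 12. Longest linear sequence: 10 steps (steps 1 to 8, then 11 and 12); steps 9 and 10 form the two-step side branch to 19.

Steps most likely to fail

Step 11. Light may also be taken up by the vinylogous ester or by the product, so that enone–alkyne photocycloaddition and photodecomposition compete with the Wolff shift, or the ketene may dimerise before the ynol ether traps it. The fallback sets out from 13 and comes back at 21, and so at 24. The rearrangement would be run without light and without the alkyne, using PhCO2Ag (0.1 equiv) and Et3N in THF–water. Water then traps ketene 20 as [(2R,3R)-3-{[(2R)-2-methylbutanoyl]oxy}-4-oxo-2-phenyl-3,4-dihydro-2H-pyran-6-yl]acetic acid F1 (Arndt–Eistert homologation). 1-Chloro-N,N,2-trimethylprop-1-en-1-amine would convert F1 into (2R,3R)-6-(2-chloro-2-oxoethyl)-4-oxo-2-phenyl-3,4-dihydro-2H-pyran-3-yl (2R)-2-methylbutanoate F2. F2 would be added slowly to Et3N and 19 in CH2Cl2 at 0 °C, so that dehydrochlorination regenerates 20 in the dark in the presence of the ketenophile. The [2+2] adduct 21 would then be heated in toluene at 80 °C as in step 11 to give 24.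

Step 8. Diazomethane may add as a 1,3-dipole across the electron-poor C5=C6 alkene, or homologate the C4 ketone, in competition with acylation. The fallback sets out from 11 and comes back at 13. Acid 11 would be converted into 12 as before, and 12 treated with N-isocyanoiminotriphenylphosphorane in CH2Cl2. α-Addition of the isocyanide carbon to the acid chloride should give (2R,3R)-6-{chloro[(triphenyl-λ5-phosphanylidene)hydrazinylidene]acetyl}-4-oxo-2-phenyl-3,4-dihydro-2H-pyran-3-yl (2R)-2-methylbutanoate F3. Aqueous work-up would hydrolyse the P=N bond to (2R,3R)-6-[chloro(hydrazinylidene)acetyl]-4-oxo-2-phenyl-3,4-dihydro-2H-pyran-3-yl (2R)-2-methylbutanoate F4. Et3N would then remove HCl to give 13 through the nitrile imine tautomer, with no free diazomethane present at any point.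

Step 6. Acetate still bound to manganese may be transferred in competition with the chiral carboxylate, and facial selectivity at C3 may be incomplete. The fallback sets out from 8 and comes back at 10. The lithium enolate of 8 (LiN(SiMe3)2, THF, −78 °C, kept cold to prevent ring opening) would be hydroxylated with 2-(benzenesulfonyl)-3-phenyloxaziridine on the face opposite phenyl to give tert-butyl (2R,3R)-3-hydroxy-4-oxo-2-phenyl-3,4-dihydro-2H-pyran-6-carboxylate F5. F5 would then be esterified with 9 (EDC·HCl, DMAP cat., CH2Cl2, 0 °C) to give 10.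

Further compounds
F1 | step 11 | [(2R,3R)-3-{[(2R)-2-methylbutanoyl]oxy}-4-oxo-2-phenyl-3,4-dihydro-2H-pyran-6-yl]acetic acid | CC[C@@H](C)C(=O)O[C@H]1C(=O)C=C(CC(=O)O)O[C@@H]1c1ccccc1
F2 | step 11 | (2R,3R)-6-(2-chloro-2-oxoethyl)-4-oxo-2-phenyl-3,4-dihydro-2H-pyran-3-yl (2R)-2-methylbutanoate | CC[C@@H](C)C(=O)O[C@H]1C(=O)C=C(CC(=O)Cl)O[C@@H]1c1ccccc1
F3 | step 8 | (2R,3R)-6-{chloro[(triphenyl-λ5-phosphanylidene)hydrazinylidene]acetyl}-4-oxo-2-phenyl-3,4-dihydro-2H-pyran-3-yl (2R)-2-methylbutanoate | CC[C@@H](C)C(=O)O[C@H]1C(=O)C=C(C(=O)C(Cl)=NN=P(c2ccccc2)(c2ccccc2)c2ccccc2)O[C@@H]1c1ccccc1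
F4 | step 8 | (2R,3R)-6-[chloro(hydrazinylidene)acetyl]-4-oxo-2-phenyl-3,4-dihydro-2H-pyran-3-yl (2R)-2-methylbutanoate | CC[C@@H](C)C(=O)O[C@H]1C(=O)C=C(C(=O)C(Cl)=NN)O[C@@H]1c1ccccc1
F5 | step 6 | tert-butyl (2R,3R)-3-hydroxy-4-oxo-2-phenyl-3,4-dihydro-2H-pyran-6-carboxylate | O[C@H]1C(=O)C=C(C(=O)OC(C)(C)C)O[C@@H]1c1ccccc1
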